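**Plan**
- Retrosynthetic cuts: the coumarate ester C–O bond first, then the C2–C3 bond of the dihydrofuran ring, then the aryl C3a–C3 bond (aryl bromide + acetate enolate) and the O1–C2 bond (phenol + benzylic chloride).
- Forward: both benzene rings are bought. Dihydroconiferyl alcohol is brominated, O-alkylated with the vanillyl unit, homologated to the arylacetate and diazotised. The dihydrofuran ring (O1–C2–C3–C3a–C7a) is the only ring made and closes last, by C2–C3 bond formation.
- Enabling feature: C2 is benzylic and carries O1 and an electron-rich 4-oxyaryl ring, so in the open form its C–H bond is doubly activated and lies 1,5 to C3. C3 bears the future C3–CH2O carbon as an ester, which makes C3 a donor/acceptor carbene.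
- Helpers: diazo group (lost as N2), ester (reduced to CH2OH), benzyl on the phenol (removed by H2 before the alkene arrives), TBS on the propanol (removed by HF at the end).
- Stereochemistry: C2 (R) comes from a chiral Rh(II) carboxylate in the C–H insertion. C3 forms cis, is epimerised to trans and is frozen by reduction (3S in the target).

Key step: step 7

Remark on the chemistry: the (S)-tert-leucinate catalyst is assumed, by analogy with simpler 2-(benzyloxy)aryl diazoacetates, to give the 2R centre. If the insertion product proves to be the antipode, the (R)-catalyst is used and nothing else changes.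

Step 1
Reactants: 1 dihydroconiferyl alcohol [4-(3-hydroxypropyl)-2-methoxyphenol]
Product: 2 2-bromo-4-(3-hydroxypropyl)-6-methoxyphenol
Conditions: NBS (1.0 equiv), i-Pr2NH (cat.), CH2Cl2, 0 °C, dark
Reagents that add atoms: N-bromosuccinimide, O=C1CCC(=O)N1Br
Why: Electrophilic aromatic bromination of a para-blocked phenol (amine-catalysed ortho-bromination) should go to the only free position ortho to the OH, as in vanillin to 5-bromovanillin, and the primary alcohol is inert to NBS at 0 °C.

Step 2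
Reactants: 3 4-(benzyloxy)-3-methoxybenzyl alcohol
Product: 4 4-(benzyloxy)-3-methoxybenzyl chloride
Conditions: SOCl2 (1.2 equiv), CH2Cl2, 0 °C to rt
Reagents that add atoms: thionyl chloride, ClS(Cl)=O
Why: Chlorodehydroxylation of an electron-rich benzylic alcohol via its chlorosulfite is fast at 0 °C, where the aryl benzyl ether survives.

Step 3
Reactants: 2 2-bromo-4-(3-hydroxypropyl)-6-methoxyphenol; 4 4-(benzyloxy)-3-methoxybenzyl chloride
Product: 5 3-[3-bromo-4-{[4-(benzyloxy)-3-methoxyphenyl]methoxy}-5-methoxyphenyl]propan-1-ol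
Conditions: K2CO3, TBAI (cat.), DMF, rt to 50 °C
Reagents that add atoms: none
Why: Williamson ether synthesis, in which K2CO3 deprotonates only the phenol so that the phenoxide, not the aliphatic alcohol, is alkylated by the benzylic chloride; this sets the O1–C2 bond.

Step 4
Reactants: 5 3-[3-bromo-4-{[4-(benzyloxy)-3-methoxyphenyl]methoxy}-5-methoxyphenyl]propan-1-ol
Product: 6 {3-[3-bromo-4-{[4-(benzyloxy)-3-methoxyphenyl]methoxy}-5-methoxyphenyl]propoxy}(tert-butyl)dimethylsilane
Conditions: TBSCl, imidazole, DMF, rt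
Reagents that add atoms: tert-butyldimethylsilyl chloride, CC(C)(C)[Si](C)(C)Cl
Why: Standard imidazole-mediated silylation of the only free hydroxyl masks the O–H bond, which would otherwise intercept the carbene of step 7.

Step 5
Reactants: 6 {3-[3-bromo-4-{[4-(benzyloxy)-3-methoxyphenyl]methoxy}-5-methoxyphenyl]propoxy}(tert-butyl)dimethylsilane
Product: 7 methyl 2-[2-{[4-(benzyloxy)-3-methoxyphenyl]methoxy}-5-{3-[(tert-butyldimethylsilyl)oxy]propyl}-3-methoxyphenyl]acetate
Conditions: Zn dust (TMSCl-activated), BrCH2CO2Me, THF, 40 °C; then 6, Pd2(dba)3 (2.5 mol %), XPhos (10 mol %), THF, 65 °C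
Reagents that add atoms: methyl bromoacetate (delivered as its zinc enolate), BrCC(=O)OC
Why: Pd-catalysed α-arylation of an ester zinc enolate (Negishi-type coupling of a Reformatsky reagent) runs under neutral conditions that silyl and benzyl ethers tolerate, and the bulky biarylphosphine should allow oxidative addition into the electron-rich ortho-alkoxy bromide.

Step 6
Reactants: 7 methyl 2-[2-{[4-(benzyloxy)-3-methoxyphenyl]methoxy}-5-{3-[(tert-butyldimethylsilyl)oxy]propyl}-3-methoxyphenyl]acetate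
Product: 8 methyl 2-[2-{[4-(benzyloxy)-3-methoxyphenyl]methoxy}-5-{3-[(tert-butyldimethylsilyl)oxy]propyl}-3-methoxyphenyl]-2-diazoacetate
Conditions: p-ABSA, DBU, MeCN, 0 °C to rt
Reagents that add atoms: 4-acetamidobenzenesulfonyl azide, CC(=O)Nc1ccc(cc1)S(=O)(=O)N=[N+]=[N-]
Why: Regitz diazo transfer to the benzylic ester enolate is the standard entry to aryl diazoacetates and touches neither the ethers nor the silyl group.

Step 7
Reactants: 8 methyl 2-[2-{[4-(benzyloxy)-3-methoxyphenyl]methoxy}-5-{3-[(tert-butyldimethylsilyl)oxy]propyl}-3-methoxyphenyl]-2-diazoacetate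
Product: 9 methyl (2R,3S)-2-[4-(benzyloxy)-3-methoxyphenyl]-5-{3-[(tert-butyldimethylsilyl)oxy]propyl}-7-methoxy-2,3-dihydro-1-benzofuran-3-carboxylate (cis)
Conditions: Rh2(S-PTTL)4 (2 mol %), toluene, −78 to −40 °C
Reagents that add atoms: none
Why: Rh(II) extrudes N2 from 8 to give a donor/acceptor rhodium carbene at C3 (aryl donor, ester acceptor), which inserts through a concerted, asynchronous, hydride-transfer-like three-centre transition state into one of the two enantiotopic benzylic C–H bonds of the ArCH2–O ether lying 1,5 to the carbene carbon. The closest known reaction type is the chiral dirhodium(II) carboxylate-catalysed intramolecular C–H insertion of 2-(benzyloxy)aryl diazoacetates to cis-2-aryl-2,3-dihydrobenzofuran-3-carboxylates. The dihydrofuran ring (O1–C2–C3–C3a–C7a) closes by C2–C3 bond formation in a 1,5-insertion, the only insertion that gives an unstrained ring. C2 is set by the catalyst, whose N-phthaloyl-tert-leucinate ligands select which enantiotopic hydrogen is replaced (2R expected from the S-catalyst); C3 is set relative to C2 by the compact insertion geometry, which should place aryl and ester cis (kinetic, 3S), and is corrected in step 8. The step needs chemoselectivity for this C–H bond over aromatic cycloaddition, oxonium ylide formation and carbene dimerisation; the bond is activated twice (α-oxygen and p-alkoxyaryl), the donor/acceptor carbene is selective, no O–H bond is present and the temperature is low.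

Step 8
Reactants: 9 methyl (2R,3S)-2-[4-(benzyloxy)-3-methoxyphenyl]-5-{3-[(tert-butyldimethylsilyl)oxy]propyl}-7-methoxy-2,3-dihydro-1-benzofuran-3-carboxylate
Product: 10 methyl (2R,3R)-2-[4-(benzyloxy)-3-methoxyphenyl]-5-{3-[(tert-butyldimethylsilyl)oxy]propyl}-7-methoxy-2,3-dihydro-1-benzofuran-3-carboxylate (trans)
Conditions: NaOMe (0.3 equiv), MeOH/THF, 0 °C to rt
Reagents that add atoms: none
Why: Base-catalysed epimerisation at C3 through the ester enolate should give the thermodynamically favoured trans isomer, while C2 keeps its configuration because ring-opening β-elimination (reverse 5-endo-trig) has the C2–O bond near the nodal plane of the enolate and is stereoelectronically disfavoured.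

Step 9
Reactants: 10 methyl (2R,3R)-2-[4-(benzyloxy)-3-methoxyphenyl]-5-{3-[(tert-butyldimethylsilyl)oxy]propyl}-7-methoxy-2,3-dihydro-1-benzofuran-3-carboxylate
Product: 11 [(2R,3S)-2-[4-(benzyloxy)-3-methoxyphenyl]-5-{3-[(tert-butyldimethylsilyl)oxy]propyl}-7-methoxy-2,3-dihydro-1-benzofuran-3-yl]methanol
Conditions: LiAlH4, THF, 0 °C; Rochelle salt work-up
Reagents that add atoms: none
Why: Hydride reduction of the ester to the primary alcohol removes the acidity at C3 and so fixes the trans relationship, and alkyl silyl and benzyl ethers are inert to LiAlH4 at 0 °C.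

Step 10
Reactants: 11 [(2R,3S)-2-[4-(benzyloxy)-3-methoxyphenyl]-5-{3-[(tert-butyldimethylsilyl)oxy]propyl}-7-methoxy-2,3-dihydro-1-benzofuran-3-yl]methanol
Product: 12 4-[(2R,3S)-5-{3-[(tert-butyldimethylsilyl)oxy]propyl}-3-(hydroxymethyl)-7-methoxy-2,3-dihydro-1-benzofuran-2-yl]-2-methoxyphenol
Conditions: H2 (1 atm), 10 % Pd/C, EtOAc, rt, stopped at full conversion
Reagents that add atoms: none
Why: Catalytic hydrogenolysis cleaves the acyclic aryl benzyl ether faster than the cyclic benzylic C2–O1 bond, and it is placed here because the cinnamate alkene introduced next would not survive it.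

Step 11
Reactants: 12 4-[(2R,3S)-5-{3-[(tert-butyldimethylsilyl)oxy]propyl}-3-(hydroxymethyl)-7-methoxy-2,3-dihydro-1-benzofuran-2-yl]-2-methoxyphenol; 13 (E)-4-hydroxycinnamic acid (p-coumaric acid)
Product: 14 [(2R,3S)-5-{3-[(tert-butyldimethylsilyl)oxy]propyl}-2-(4-hydroxy-3-methoxyphenyl)-7-methoxy-2,3-dihydro-1-benzofuran-3-yl]methyl (E)-3-(4-hydroxyphenyl)prop-2-enoate
Conditions: PPh3, DIAD, THF, 0 °C to rt
Reagents that add atoms: none
Why: Mitsunobu esterification, in which the carboxylic acid (pKa about 4.5) is the pronucleophile that protonates the betaine and attacks the primary alkoxyphosphonium carbon, so the far less acidic phenols should stay free, as known for phenolic acids with phenolic alcohols; no stereocentre is involved.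

Step 12
Reactants: 14 [(2R,3S)-5-{3-[(tert-butyldimethylsilyl)oxy]propyl}-2-(4-hydroxy-3-methoxyphenyl)-7-methoxy-2,3-dihydro-1-benzofuran-3-yl]methyl (E)-3-(4-hydroxyphenyl)prop-2-enoate
Product: 15 [(2R,3S)-2-(4-hydroxy-3-methoxyphenyl)-5-(3-hydroxypropyl)-7-methoxy-2,3-dihydro-1-benzofuran-3-yl]methyl (E)-3-(4-hydroxyphenyl)prop-2-enoate (target)
Conditions: HF·pyridine, pyridine/THF, 0 °C to rt
Reagents that add atoms: none
Why: Fluoride-driven desilylation of the primary TBS ether under buffered, non-basic conditions should leave the cinnamate ester, the phenols and both stereocentres untouched.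

**Compound list**
1 | dihydroconiferyl alcohol, 4-(3-hydroxypropyl)-2-methoxyphenol | COc1cc(CCCO)ccc1O | starting material
2 | 2-bromo-4-(3-hydroxypropyl)-6-methoxyphenol | COc1cc(CCCO)cc(Br)c1O | intermediate
3 | 4-(benzyloxy)-3-methoxybenzyl alcohol | COc1cc(CO)ccc1OCc1ccccc1 | starting material
4 | 4-(benzyloxy)-3-methoxybenzyl chloride | COc1cc(CCl)ccc1OCc1ccccc1 | intermediate
5 | 3-[3-bromo-4-{[4-(benzyloxy)-3-methoxyphenyl]methoxy}-5-methoxyphenyl]propan-1-ol | COc1cc(CCCO)cc(Br)c1OCc1ccc(OCc2ccccc2)c(OC)c1 | intermediate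
6 | {3-[3-bromo-4-{[4-(benzyloxy)-3-methoxyphenyl]methoxy}-5-methoxyphenyl]propoxy}(tert-butyl)dimethylsilane | COc1cc(CCCO[Si](C)(C)C(C)(C)C)cc(Br)c1OCc1ccc(OCc2ccccc2)c(OC)c1 | intermediate
7 | methyl 2-[2-{[4-(benzyloxy)-3-methoxyphenyl]methoxy}-5-{3-[(tert-butyldimethylsilyl)oxy]propyl}-3-methoxyphenyl]acetate | COC(=O)Cc1cc(CCCO[Si](C)(C)C(C)(C)C)cc(OC)c1OCc1ccc(OCc2ccccc2)c(OC)c1 | intermediate
8 | methyl 2-[2-{[4-(benzyloxy)-3-methoxyphenyl]methoxy}-5-{3-[(tert-butyldimethylsilyl)oxy]propyl}-3-methoxyphenyl]-2-diazoacetate | COC(=O)C(=[N+]=[N-])c1cc(CCCO[Si](C)(C)C(C)(C)C)cc(OC)c1OCc1ccc(OCc2ccccc2)c(OC)c1 | intermediate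
9 | methyl (2R,3S)-2-[4-(benzyloxy)-3-methoxyphenyl]-5-{3-[(tert-butyldimethylsilyl)oxy]propyl}-7-methoxy-2,3-dihydro-1-benzofuran-3-carboxylate (cis) | COc1cc([C@@H]2Oc3c(OC)cc(CCCO[Si](C)(C)C(C)(C)C)cc3[C@@H]2C(=O)OC)ccc1OCc1ccccc1 | intermediate
10 | methyl (2R,3R)-2-[4-(benzyloxy)-3-methoxyphenyl]-5-{3-[(tert-butyldimethylsilyl)oxy]propyl}-7-methoxy-2,3-dihydro-1-benzofuran-3-carboxylate (trans) | COc1cc([C@@H]2Oc3c(OC)cc(CCCO[Si](C)(C)C(C)(C)C)cc3[C@H]2C(=O)OC)ccc1OCc1ccccc1 | intermediate
11 | [(2R,3S)-2-[4-(benzyloxy)-3-methoxyphenyl]-5-{3-[(tert-butyldimethylsilyl)oxy]propyl}-7-methoxy-2,3-dihydro-1-benzofuran-3-yl]methanol | COc1cc([C@@H]2Oc3c(OC)cc(CCCO[Si](C)(C)C(C)(C)C)cc3[C@H]2CO)ccc1OCc1ccccc1 | intermediate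
12 | 4-[(2R,3S)-5-{3-[(tert-butyldimethylsilyl)oxy]propyl}-3-(hydroxymethyl)-7-methoxy-2,3-dihydro-1-benzofuran-2-yl]-2-methoxyphenol | COc1cc([C@@H]2Oc3c(OC)cc(CCCO[Si](C)(C)C(C)(C)C)cc3[C@H]2CO)ccc1O | intermediate
13 | (E)-4-hydroxycinnamic acid (p-coumaric acid) | OC(=O)/C=C/c1ccc(O)cc1 | starting material
14 | [(2R,3S)-5-{3-[(tert-butyldimethylsilyl)oxy]propyl}-2-(4-hydroxy-3-methoxyphenyl)-7-methoxy-2,3-dihydro-1-benzofuran-3-yl]methyl (E)-3-(4-hydroxyphenyl)prop-2-enoate | COc1cc([C@@H]2Oc3c(OC)cc(CCCO[Si](C)(C)C(C)(C)C)cc3[C@H]2COC(=O)/C=C/c2ccc(O)cc2)ccc1O | intermediate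
15 | [(2R,3S)-2-(4-hydroxy-3-methoxyphenyl)-5-(3-hydroxypropyl)-7-methoxy-2,3-dihydro-1-benzofuran-3-yl]methyl (E)-3-(4-hydroxyphenyl)prop-2-enoate | COc1cc([C@@H]2Oc3c(OC)cc(CCCO)cc3[C@H]2COC(=O)/C=C/c2ccc(O)cc2)ccc1O | target

**Step count**
Total steps: 12. Longest linear sequence: 11 steps (1 to 15 through steps 1 and 3–12; equally 3 to 15 through steps 2–12).

**Steps most likely to fail**

Step 7. The catalyst may discriminate poorly between the two enantiotopic benzylic hydrogens of this doubly ortho-substituted, electron-rich substrate, or the carbene may be diverted into aromatic cycloaddition, ylide formation or dimerisation. The fallback closes the ring by C2–O1 bond formation under auxiliary control. It sets out from 7. Saponification (LiOH, THF/H2O) should give 2-[2-{[4-(benzyloxy)-3-methoxyphenyl]methoxy}-5-{3-[(tert-butyldimethylsilyl)oxy]propyl}-3-methoxyphenyl]acetic acid F1. Coupling with (R)-4-benzyl-1,3-oxazolidin-2-one (DCC, DMAP, CH2Cl2) gives the N-acyl oxazolidinone F2. Bu2BOTf and i-Pr2NEt at −78 °C convert it into the (Z)-dibutylboron enolate F3, which adds to 4-(benzyloxy)-3-methoxybenzaldehyde in an Evans syn-aldol reaction to give the (2R,3R)-aldol adduct F4; this sets the future C3. LiBH4 removes the auxiliary and gives the (1R,2S)-1,3-diol F5. Hydrogenolysis (H2, Pd/C, EtOAc) cleaves all three benzylic ethers to the bis-phenol diol F6. Mild acid (PPTS, CH2Cl2, rt) ionises the 4-hydroxybenzylic alcohol to a p-quinone methide, which the neighbouring phenol captures 5-exo, anti to the CH2OH arm, to give the trans ring. The sequence comes back to the route at 12.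

Step 5. Oxidative addition into the hindered, electron-rich aryl bromide may be slow, so that protodebromination and self-condensation of the zinc enolate take over. The fallback builds the diazo ester without a cross-coupling and sets out from 6. Bromine–lithium exchange (n-BuLi, THF, −78 °C) gives the aryllithium F7. Inverse addition to excess dimethyl oxalate gives methyl 2-[2-{[4-(benzyloxy)-3-methoxyphenyl]methoxy}-5-{3-[(tert-butyldimethylsilyl)oxy]propyl}-3-methoxyphenyl]-2-oxoacetate F8. Condensation with p-toluenesulfonyl hydrazide gives the tosylhydrazone F9, and DBU in CH2Cl2 (Bamford–Stevens elimination of sulfinate) gives the diazo ester. The sequence comes back to the route at 8, so step 6 is also bypassed.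

Step 11. A phenol may be O-alkylated, or the activated β-branched alcohol may eliminate, instead of clean carboxylate attack. The fallback gives up chemoselective activation in favour of exhaustive acylation and selective unmasking, and sets out from 12. Acylation of both the primary alcohol and the guaiacyl phenol with commercial (E)-4-acetoxycinnamic acid (EDC·HCl, DMAP, CH2Cl2) gives the bis[(E)-4-acetoxycinnamate] F10. Pyrrolidine in CH2Cl2 at 0 °C then cleaves the three aryl esters (two acetates and the aryl cinnamate) by aminolysis, which is much faster than attack on the alkyl cinnamate. The sequence comes back to the route at 14.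

**Further compounds**
F1 | step 7 | 2-[2-{[4-(benzyloxy)-3-methoxyphenyl]methoxy}-5-{3-[(tert-butyldimethylsilyl)oxy]propyl}-3-methoxyphenyl]acetic acid | OC(=O)Cc1cc(CCCO[Si](C)(C)C(C)(C)C)cc(OC)c1OCc1ccc(OCc2ccccc2)c(OC)c1
F2 | step 7 | (4R)-4-benzyl-3-{2-[2-{[4-(benzyloxy)-3-methoxyphenyl]methoxy}-5-{3-[(tert-butyldimethylsilyl)oxy]propyl}-3-methoxyphenyl]acetyl}-1,3-oxazolidin-2-one | O=C1OC[C@@H](Cc2ccccc2)N1C(=O)Cc1cc(CCCO[Si](C)(C)C(C)(C)C)cc(OC)c1OCc1ccc(OCc2ccccc2)c(OC)c1
F3 | step 7 | (Z)-dibutylboron enolate of F2 | CCCCB(CCCC)O/C(=C\c1cc(CCCO[Si](C)(C)C(C)(C)C)cc(OC)c1OCc1ccc(OCc2ccccc2)c(OC)c1)N1C(=O)OC[C@H]1Cc1ccccc1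
F4 | step 7 | (4R)-4-benzyl-3-[(2R,3R)-3-[4-(benzyloxy)-3-methoxyphenyl]-2-[2-{[4-(benzyloxy)-3-methoxyphenyl]methoxy}-5-{3-[(tert-butyldimethylsilyl)oxy]propyl}-3-methoxyphenyl]-3-hydroxypropanoyl]-1,3-oxazolidin-2-one | O=C1OC[C@@H](Cc2ccccc2)N1C(=O)[C@H](c1cc(CCCO[Si](C)(C)C(C)(C)C)cc(OC)c1OCc1ccc(OCc2ccccc2)c(OC)c1)[C@@H](O)c1ccc(OCc2ccccc2)c(OC)c1
F5 | step 7 | (1R,2S)-1-[4-(benzyloxy)-3-methoxyphenyl]-2-[2-{[4-(benzyloxy)-3-methoxyphenyl]methoxy}-5-{3-[(tert-butyldimethylsilyl)oxy]propyl}-3-methoxyphenyl]propane-1,3-diol | OC[C@H](c1cc(CCCO[Si](C)(C)C(C)(C)C)cc(OC)c1OCc1ccc(OCc2ccccc2)c(OC)c1)[C@@H](O)c1ccc(OCc2ccccc2)c(OC)c1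
F6 | step 7 | (1R,2S)-2-[5-{3-[(tert-butyldimethylsilyl)oxy]propyl}-2-hydroxy-3-methoxyphenyl]-1-(4-hydroxy-3-methoxyphenyl)propane-1,3-diol | OC[C@H](c1cc(CCCO[Si](C)(C)C(C)(C)C)cc(OC)c1O)[C@@H](O)c1ccc(O)c(OC)c1
F7 | step 5 | [2-{[4-(benzyloxy)-3-methoxyphenyl]methoxy}-5-{3-[(tert-butyldimethylsilyl)oxy]propyl}-3-methoxyphenyl]lithium | [Li]c1cc(CCCO[Si](C)(C)C(C)(C)C)cc(OC)c1OCc1ccc(OCc2ccccc2)c(OC)c1
F8 | step 5 | methyl 2-[2-{[4-(benzyloxy)-3-methoxyphenyl]methoxy}-5-{3-[(tert-butyldimethylsilyl)oxy]propyl}-3-methoxyphenyl]-2-oxoacetate | COC(=O)C(=O)c1cc(CCCO[Si](C)(C)C(C)(C)C)cc(OC)c1OCc1ccc(OCc2ccccc2)c(OC)c1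
F9 | step 5 | methyl 2-[2-{[4-(benzyloxy)-3-methoxyphenyl]methoxy}-5-{3-[(tert-butyldimethylsilyl)oxy]propyl}-3-methoxyphenyl]-2-[2-(4-methylbenzenesulfonyl)hydrazinylidene]acetate | COC(=O)C(=NNS(=O)(=O)c1ccc(C)cc1)c1cc(CCCO[Si](C)(C)C(C)(C)C)cc(OC)c1OCc1ccc(OCc2ccccc2)c(OC)c1
F10 | step 11 | 4-[(2R,3S)-3-({[(E)-3-(4-acetoxyphenyl)prop-2-enoyl]oxy}methyl)-5-{3-[(tert-butyldimethylsilyl)oxy]propyl}-7-methoxy-2,3-dihydro-1-benzofuran-2-yl]-2-methoxyphenyl (E)-3-(4-acetoxyphenyl)prop-2-enoate | COc1cc([C@@H]2Oc3c(OC)cc(CCCO[Si](C)(C)C(C)(C)C)cc3[C@H]2COC(=O)/C=C/c2ccc(OC(C)=O)cc2)ccc1OC(=O)/C=C/c1ccc(OC(C)=O)cc1
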